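**Plan**
Locants: C1 methyl-bearing fusion carbon, C2, C3, C4 isopropyl carbinol, C5 fusion CH, C6 ester carbon, C7 (CH2), C8(CH3)=C9, C10 (CH2); five-membered ring C1–C5, seven-membered ring C1, C5–C10.
Retrosynthesis cuts the C6–O acyl bond, then the C4–isopropyl bond (back to a C4 ketone), then C6–C7 and C1–C10 of the seven-membered ring.
Enabling feature: C7–C8(CH3)=C9–C10 is an intact isoprene unit in the seven-membered ring, flanked by oxygenated C6 and quaternary C1, so a carbene carbon (C6) on a cyclopentene double bond (C5=C1) can take up isoprene by cyclopropanation and Cope rearrangement.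
Forward: 3-methylcyclopent-2-en-1-one supplies the five-membered ring and becomes an alkenyl(methoxy)carbene complex of zerovalent chromium; isoprene is annulated in one operation, closing the seven-membered ring as a C5=C6 enol ether; the enol ether is locked as a dioxolane, C4 is rebuilt as the isopropyl carbinol, C6 is unmasked and reduced, and the ester goes on last.
Stereochemistry: a CBS reduction sets a temporary C4 carbinol (S) whose silyl ether steers C1 (Cope bonding anti) and C5 (protonation anti); C4 is then set by organocerium addition anti to the angular methyl, and C6 by reduction directed from the new C4 hydroxyl.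

Key step: step 5

Remark: CIP descriptors use the locants above; the C5 descriptor changes from R (13–17) to S (18, 20) only because substituent priorities change, not the geometry.

Step 1
Reactants: 1 3-methylcyclopent-2-en-1-one
Product: 3 2-bromo-3-methylcyclopent-2-en-1-one, via dibromo ketone 2 (not isolated)
Conditions: Br2, CH2Cl2, 0 °C; then Et3N, 0 °C → rt
Reagents that add atoms: bromine, BrBr
Why: Bromine adds across the enone double bond and Et3N removes HBr from dibromide 2 by E1cB elimination, the standard addition–elimination α-bromination of cyclic enones, which places the halogen on the future C5 as the handle for metalation.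

Step 2
Reactants: 3 2-bromo-3-methylcyclopent-2-en-1-one
Product: 4 (S)-2-bromo-3-methylcyclopent-2-en-1-ol
Conditions: (R)-2-methyl-CBS-oxazaborolidine (10 mol %), BH3·SMe2, THF, −20 °C
Reagents that add atoms: none
Why: Corey–Bakshi–Shibata reduction, in which the bromoalkene arm acts as the large ketone substituent, so the (R)-catalyst should deliver hydride to the face that gives the (S)-carbinol, the centre that later steers C1 and C5.

Step 3
Reactants: 4 (S)-2-bromo-3-methylcyclopent-2-en-1-ol
Product: 5 (S)-[(2-bromo-3-methylcyclopent-2-en-1-yl)oxy](tert-butyl)dimethylsilane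
Conditions: TBSCl, imidazole, DMF, rt
Reagents that add atoms: tert-butyldimethylsilyl chloride, CC(C)(C)[Si](C)(C)Cl
Why: Imidazole-promoted silylation of a secondary allylic alcohol, giving an ether that tolerates t-BuLi, the carbene chemistry and mild acid and is bulky enough to serve as the steering group.

Step 4
Reactants: 5 (S)-[(2-bromo-3-methylcyclopent-2-en-1-yl)oxy](tert-butyl)dimethylsilane; 6 chromium hexacarbonyl
Product: 9 pentacarbonyl{[(5S)-5-(tert-butyldimethylsilyloxy)-2-methylcyclopent-1-en-1-yl](methoxy)methylidene}chromium, via vinyllithium 7 (not isolated), via lithium acylchromate 8 (not isolated)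
Conditions: t-BuLi (2.1 equiv), Et2O, −78 °C; Cr(CO)6, −78 → 0 °C; Me3OBF4, CH2Cl2, 0 °C
Reagents that add atoms: trimethyloxonium tetrafluoroborate, C[O+](C)C.F[B-](F)(F)F
Why: Bromine–lithium exchange followed by the Fischer carbene synthesis (organolithium addition to a CO ligand of Cr(CO)6, then O-methylation of the acylchromate); the vinyllithium cannot eliminate the neighbouring silyloxy group inside the five-membered ring and is kept cold to prevent O-to-C silyl migration.

Step 5
Reactants: 9 the chromium carbene complex; 10 isoprene
Product: 12 bicyclic methyl enol ether (1R,4S) with C5=C6(OMe) and C8(CH3)=C9, via cis-divinylcyclopropane 11 (not isolated)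
Conditions: isoprene (10 equiv), 1,4-dioxane, sealed tube, 90 °C
Reagents that add atoms: none
Why: Proposed new method: thermal loss of one CO from 9 lets isoprene bind, the electrophilic carbene carbon C6 bonds to the CH2 terminus next to the methyl-bearing carbon, the chromacyclobutane collapses by reductive elimination to the 1-alkenyl-2-vinylcyclopropane 11, and its cis isomer undergoes a boat [3,3] shift (divinylcyclopropane Cope rearrangement) that breaks C6–C8 and forms C1–C10, so that C6–C7 and C1–C10 remain as the two new skeletal bonds. The closest known reaction type is the tandem cyclopropanation–Cope formal [4+3] of alkoxy(alkenyl)carbene complexes of chromium with 2-silyloxy- and 2-amino-1,3-dienes, together with the cyclopropanation of unactivated 1,3-dienes by alkoxycarbene complexes; new here is the pairing of an unactivated 2-alkyl diene with a tetrasubstituted cycloalkenyl carbene. The seven-membered ring is closed not by a direct cyclisation but by this concerted, strain-driven ring expansion of the cyclopropane, in which both alkenes must lie over the three-membered ring. The only new stereocentre, quaternary C1, is set in that transition state: the C4 silyloxy group should force the C8 bridge and the incoming C10 onto the opposite face of the cyclopentene, with only the small methoxy group on its own side, so C1–C10 forms anti to OTBS (1R from 4S); the stereocentres of 11 are erased, and its other stereoisomers should feed the reactive one by reversible homolysis of the weak, donor-substituted C6–C8 bond. The step needs cyclopropanation instead of Diels–Alder addition, which the twisted tetrasubstituted alkenyl group should shut down, and attack on the 1,1-disubstituted alkene of isoprene, which bonding at C7 should favour because it leaves the methyl-stabilised allyl unit on chromium, in line with the preference of electrophilic carbenoids for the methylated double bond of isoprene.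

Step 6
Reactants: 12 bicyclic methyl enol ether (1R,4S)
Product: 13 C6 ethylene ketal (1R,4S,5R) with trans ring fusion and C4–OTBS
Conditions: ethylene glycol (5 equiv), CSA (5 mol %), CH2Cl2, 0 °C
Reagents that add atoms: ethylene glycol, OCCO
Why: Acid-catalysed addition of a diol to an enol ether with loss of methanol (the reaction type of acetonide formation from 2-methoxypropene), in which the rate-limiting protonation at C5 should come from the face anti to the neighbouring C4 silyloxy group, putting H5 trans to the C1 methyl, while anhydrous trapping of the oxocarbenium ion avoids a free β,γ-unsaturated ketone so that C8=C9 stays in place.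

Step 7
Reactants: 13 C6 ethylene ketal (1R,4S,5R) with C4–OTBS
Product: 14 C4 alcohol (1R,4S,5R) with C6 ethylene ketal
Conditions: TBAF, THF, rt
Reagents that add atoms: none
Why: Fluoride-mediated cleavage of the silyl ether, to which the dioxolane, the trisubstituted alkene and the ring-fusion centres are inert.

Step 8
Reactants: 14 C4 alcohol (1R,4S,5R)
Product: 15 C4 ketone (1R,5R) with C6 ethylene ketal
Conditions: Dess–Martin periodinane, pyridine, CH2Cl2, 0 °C → rt
Reagents that add atoms: none
Why: Dess–Martin oxidation of a secondary alcohol under pyridine buffering, neutral enough to keep the dioxolane and to leave the now enolisable C5 centre unepimerised.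

Step 9
Reactants: 15 C4 ketone (1R,5R)
Product: 16 C4 isopropyl carbinol (1R,4R,5R) with C6 ethylene ketal
Conditions: i-PrMgCl, CeCl3, THF, −78 °C
Reagents that add atoms: isopropylmagnesium chloride, CC(C)[Mg]Cl
Why: Imamoto organocerium addition, in which the weakly basic, oxophilic reagent should add to the hindered β-ketal ketone without deprotonating C5 and should approach the cyclopentanone from the face of H5, opposite the pseudoaxial C1 methyl, giving isopropyl cis to H5 and hydroxyl cis to the methyl (4R).

Step 10
Reactants: 16 C4 isopropyl carbinol (1R,4R,5R)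
Product: 17 β-hydroxy ketone (1R,4R,5R) with C6 ketone
Conditions: PPTS, acetone/H2O (10:1), 50 °C
Reagents that add atoms: water, O
Why: Mild acid hydrolysis of a dioxolane, where the weak buffered acid should release the ketone without dehydrating the tertiary aldol, moving C8=C9 into conjugation or epimerising C5.

Step 11
Reactants: 17 β-hydroxy ketone (1R,4R,5R)
Product: 18 diol (1R,4R,5S,6S)
Conditions: Me4NBH(OAc)3, MeCN/AcOH (1:1), −20 °C
Reagents that add atoms: none
Why: Saksena–Evans hydroxyl-directed reduction, in which ligand exchange puts boron on the tertiary C4 oxygen and hydride is delivered intramolecularly to the same face of the C6 carbonyl, which should give the 1,3-anti diol (6S, H6 trans to H5), while this reagent barely reduces ketones from outside.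

Step 12
Reactants: 18 diol (1R,4R,5S,6S); 19 3,4-dimethoxybenzoyl chloride
Product: 20 (1R,4R,5S,6S)-4-hydroxy-4-isopropyl-1,8-dimethyl 5/7-fused bicyclic 8-en-6-yl 3,4-dimethoxybenzoate
Conditions: Et3N, DMAP, CH2Cl2, rt
Reagents that add atoms: none
Why: DMAP-catalysed acylation with an acid chloride, selective for the secondary C6 hydroxyl because the tertiary C4 hydroxyl next to isopropyl is too hindered, with no stereocentre touched.

**Compound list**
1 | 3-methylcyclopent-2-en-1-one | CC1=CC(=O)CC1 | starting material
2 | trans-2,3-dibromo-3-methylcyclopentan-1-one (racemic, one enantiomer drawn) | C[C@]1(Br)CCC(=O)[C@@H]1Br | intermediate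
3 | 2-bromo-3-methylcyclopent-2-en-1-one | CC1=C(Br)C(=O)CC1 | intermediate
4 | (S)-2-bromo-3-methylcyclopent-2-en-1-ol | CC1=C(Br)[C@@H](O)CC1 | intermediate
5 | (S)-[(2-bromo-3-methylcyclopent-2-en-1-yl)oxy](tert-butyl)dimethylsilane | CC1=C(Br)[C@@H](O[Si](C)(C)C(C)(C)C)CC1 | intermediate
6 | chromium hexacarbonyl | O=C=[Cr](=C=O)(=C=O)(=C=O)(=C=O)=C=O | starting material
7 | [(5S)-5-(tert-butyldimethylsilyloxy)-2-methylcyclopent-1-en-1-yl]lithium | [Li]C1=C(C)CC[C@@H]1O[Si](C)(C)C(C)(C)C | intermediate
8 | lithium pentacarbonyl{[(5S)-5-(tert-butyldimethylsilyloxy)-2-methylcyclopent-1-en-1-yl]carbonyl}chromate | [Li+].[O-]C(=[Cr](=C=O)(=C=O)(=C=O)(=C=O)=C=O)C1=C(C)CC[C@@H]1O[Si](C)(C)C(C)(C)C | intermediate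
9 | pentacarbonyl{[(5S)-5-(tert-butyldimethylsilyloxy)-2-methylcyclopent-1-en-1-yl](methoxy)methylidene}chromium (carbene carbon = C6, ring alkene = C5=C1, silyloxy carbon = C4) | COC(=[Cr](=C=O)(=C=O)(=C=O)(=C=O)=C=O)C1=C(C)CC[C@@H]1O[Si](C)(C)C(C)(C)C | intermediate
10 | isoprene (2-methylbuta-1,3-diene) | C=CC(C)=C | starting material
11 | tert-butyl{[(1S)-2-[(1S,2R)-2-ethenyl-1-methoxy-2-methylcyclopropyl]-3-methylcyclopent-2-en-1-yl]oxy}dimethylsilane (cyclopentenyl and vinyl cis on the cyclopropane) | CO[C@@]1(C2=C(C)CC[C@@H]2O[Si](C)(C)C(C)(C)C)C[C@]1(C)C=C | intermediate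
12 | (1R,4S)-4-(tert-butyldimethylsilyloxy)-6-methoxy-1,8-dimethyl 5/7-fused bicyclic 5,8-diene (C5=C6 methyl enol ether, C8=C9; C1 methyl and C4 OTBS cis) | COC1=C2[C@@H](O[Si](C)(C)C(C)(C)C)CC[C@]2(C)CC=C(C)C1 | intermediate
13 | (1R,4S,5R)-4-(tert-butyldimethylsilyloxy)-1,8-dimethyl 5/7-fused bicyclic 8-en-6-one ethylene ketal (H5 trans to C1 methyl and to OTBS) | O1CCOC12CC(C)=CC[C@@]3(C)CC[C@H](O[Si](C)(C)C(C)(C)C)[C@H]23 | intermediate
14 | (1R,4S,5R)-4-hydroxy-1,8-dimethyl 5/7-fused bicyclic 8-en-6-one ethylene ketal | O1CCOC12CC(C)=CC[C@@]3(C)CC[C@H](O)[C@H]23 | intermediate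
15 | (1R,5R)-1,8-dimethyl 5/7-fused bicyclic 8-ene-4,6-dione 6-ethylene ketal | O1CCOC12CC(C)=CC[C@@]3(C)CCC(=O)[C@H]23 | intermediate
16 | (1R,4R,5R)-4-hydroxy-4-isopropyl-1,8-dimethyl 5/7-fused bicyclic 8-en-6-one ethylene ketal (OH cis to C1 methyl, isopropyl cis to H5) | O1CCOC12CC(C)=CC[C@@]3(C)CC[C@@](O)(C(C)C)[C@H]23 | intermediate
17 | (1R,4R,5R)-4-hydroxy-4-isopropyl-1,8-dimethyl 5/7-fused bicyclic 8-en-6-one | O=C2CC(C)=CC[C@@]3(C)CC[C@@](O)(C(C)C)[C@H]23 | intermediate
18 | (1R,4R,5S,6S)-4-isopropyl-1,8-dimethyl 5/7-fused bicyclic 8-ene-4,6-diol (C6–OH trans to C4–OH and to C1 methyl) | O[C@H]2CC(C)=CC[C@@]3(C)CC[C@@](O)(C(C)C)[C@H]23 | intermediate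
19 | 3,4-dimethoxybenzoyl chloride | COc1ccc(C(=O)Cl)cc1OC | starting material
20 | (1R,4R,5S,6S)-4-hydroxy-4-isopropyl-1,8-dimethyl 5/7-fused bicyclic 8-en-6-yl 3,4-dimethoxybenzoate | COc1ccc(C(=O)O[C@H]2CC(C)=CC[C@@]3(C)CC[C@@](O)(C(C)C)[C@H]23)cc1OC | target

**Step count and risks**
Total: 12 steps. Longest linear sequence: 12 steps (1 → 20); compounds 6, 10 and 19 enter in single steps.

Most likely to fail: step 5, step 9, step 11.

Step 5. The carbene may cyclopropanate the unsubstituted double bond of isoprene, bond formation at C1 may not discriminate between the two faces, or the complex may decompose before the diene is captured. The fallback sets out from carbene complex 9 and uses the diene class for which this cascade is established. 2-(Trimethylsilyloxy)buta-1,3-diene in THF at 25–50 °C should be cyclopropanated at its silyl enol ether double bond to the silyloxy divinylcyclopropane F1. This rearranges to the C8 trimethylsilyl enol ether F2, with C8=C9 fixed by the donor group. MeLi then releases the lithium enolate F3 regiospecifically, PhNTf2 traps it as the C8 enol triflate F4, and Me2CuLi replaces the triflate by methyl, returning to the route at 12.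

Step 9. Hydride transfer from the isopropyl reagent (reduction) or enolisation at C5 may outrun addition. The fallback sets out from ketone 15. Isopropenylmagnesium bromide with CeCl3, an sp2 nucleophile without transferable β-hydrogen, should add with the same facial sense to give the isopropenyl carbinol F5. Hydrogenation over RhCl(PPh3)3, which reduces the 1,1-disubstituted alkene and spares the trisubstituted ring alkene, returns to the route at 16.

Step 11. Ligand exchange at the hindered tertiary hydroxyl may be too slow, so that reduction stalls or external hydride delivery from the open face takes over. The fallback sets out from ketone 17 and turns that substrate bias into the tool. LiBH(s-Bu)3 in THF at −78 °C should attack C6 from the face anti to the angular methyl and give the C6-epimeric diol F6. Mitsunobu esterification with 3,4-dimethoxybenzoic acid (PPh3, DIAD) then inverts C6 while installing the ester, coming back to the route at the target 20.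

Further compounds
F1 | step 5 | tert-butyl{[(1S)-2-[(1R,2S)-2-ethenyl-1-methoxy-2-(trimethylsilyloxy)cyclopropyl]-3-methylcyclopent-2-en-1-yl]oxy}dimethylsilane | CO[C@@]1(C2=C(C)CC[C@@H]2O[Si](C)(C)C(C)(C)C)C[C@]1(O[Si](C)(C)C)C=C
F2 | step 5 | (1R,4S)-4-(tert-butyldimethylsilyloxy)-6-methoxy-1-methyl-8-(trimethylsilyloxy) 5/7-fused bicyclic 5,8-diene | COC1=C2[C@@H](O[Si](C)(C)C(C)(C)C)CC[C@]2(C)CC=C(O[Si](C)(C)C)C1
F3 | step 5 | lithium C8 enolate of the (1R,4S) bicyclic C5=C6 methyl enol ether | COC1=C2[C@@H](O[Si](C)(C)C(C)(C)C)CC[C@]2(C)CC=C(O[Li])C1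
F4 | step 5 | (1R,4S)-4-(tert-butyldimethylsilyloxy)-6-methoxy-1-methyl 5/7-fused bicyclic 5,8-dien-8-yl trifluoromethanesulfonate | COC1=C2[C@@H](O[Si](C)(C)C(C)(C)C)CC[C@]2(C)CC=C(OS(=O)(=O)C(F)(F)F)C1
F5 | step 9 | (1R,4S,5R)-4-hydroxy-4-isopropenyl-1,8-dimethyl 5/7-fused bicyclic 8-en-6-one ethylene ketal | O1CCOC12CC(C)=CC[C@@]3(C)CC[C@@](O)(C(C)=C)[C@H]23
F6 | step 11 | (1R,4R,5S,6R)-4-isopropyl-1,8-dimethyl 5/7-fused bicyclic 8-ene-4,6-diol (C6 epimer of 18) | O[C@@H]2CC(C)=CC[C@@]3(C)CC[C@@](O)(C(C)C)[C@H]23
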